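**Retrosynthetic overview**

Numbering: bicyclo[3.3.1]nonane core C1–C9 (C1 isobutyryl, C5 geranyl, C8 CMe2, C9 bridging C=O); bridge C7–C10–C11–C3; cyclopentane C3–C11–C12(Me2)–C13–C14; C15 is the isobutyryl C=O. The plan rests on the seven-membered ring C3–C2–C1–C8–C7–C10–C11. In it CMe2 (C8) stands between C1 and C7, which is the imprint of a cis-2,2-dimethylcyclopropane C1–C8–C7 carrying two alkenyl arms.
Last bonds, in retro order: C1–C15 (bridgehead acylation), C5–C4 (transannular thio-Claisen, ring A and cage), C6–C7 (6-exo radical, ring B), C1–C9 (aldol). The cap C9–C5(geranyl)–C6 is laid on the cycloheptene face that carries C4.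
Before that come the C3–C14 alkylation (cyclopentane) and the [3,3] shift (C3–C11 made, C1–C7 broken) of a divinylcyclopropane built from (1R,3S)-caronaldehyde ester.
Ring order: cyclopropane (bought), then the seven-membered ring, the cyclopentane, ring B, and ring A (cage).
C4 is carried as an S-ethyl thioester, so that the last ring closure, which gives a non-enolisable 1,3-diketone, is driven by loss of thiolate.

Key step: step 9

Assumption: 7 (methyl ester of (1R)-cis-caronaldehydic acid, a pyrethroid intermediate) is taken as a purchasable single enantiomer, and C5 and C9 are carried as epimer mixtures in 22–26 because both centres are erased later (C9 oxidised, C5 enolised).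

**Step 1**
Reactants: 1 3,3-dimethyloxolan-2-one (α,α-dimethyl-γ-butyrolactone)
Product: 3 methyl 4-chloro-2,2-dimethylbutanoate, via 4-chloro-2,2-dimethylbutanoyl chloride 2 (not isolated)
Conditions: SOCl2, ZnCl2 (cat.), 75 °C; then MeOH, 0 °C → rt
Reagents that add atoms: thionyl chloride, ClS(Cl)=O; methanol, CO
Why: Lewis-acid-assisted ring opening of the γ-lactone by thionyl chloride (chloride cleaves the alkyl C–O bond) should give the ω-chloro acid chloride, which methanol esterifies; no stereocentre is involved.

**Step 2**
Reactants: 3 methyl 4-chloro-2,2-dimethylbutanoate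
Product: 4 4-chloro-2,2-dimethylbutan-1-ol
Conditions: DIBAL-H (2.2 equiv), CH2Cl2, −78 → 0 °C; Rochelle salt
Reagents that add atoms: none
Why: Hydride reduction of the ester leaves the primary chloride alone, and the weakly nucleophilic aluminium alkoxide with a cold neutral work-up should avoid closure to 3,3-dimethyloxolane.

**Step 3**
Reactants: 4 4-chloro-2,2-dimethylbutan-1-ol
Product: 5 5-[(4-chloro-2,2-dimethylbutyl)sulfanyl]-1-phenyl-1H-tetrazole
Conditions: 1-phenyl-1H-tetrazole-5-thiol, PPh3, DIAD, THF, 0 → 40 °C
Reagents that add atoms: 1-phenyl-1H-tetrazole-5-thiol, Sc1nnnn1-c1ccccc1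
Why: In this Mitsunobu thioetherification the acidic thiol displaces the oxyphosphonium group at the neopentyl carbon C11 under neutral conditions, so no free alkoxide can attack C14–Cl.

**Step 4**
Reactants: 5 the tetrazolyl sulfide
Product: 6 5-[(4-chloro-2,2-dimethylbutyl)sulfonyl]-1-phenyl-1H-tetrazole
Conditions: (NH4)6Mo7O24·4H2O (cat.), 30% H2O2, EtOH, 0 °C → rt
Reagents that add atoms: hydrogen peroxide, OO
Why: Molybdate-catalysed peroxide oxidation takes the sulfide to the sulfone, and the alkyl chloride is inert to it.

**Step 5**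
Reactants: 6 the PT sulfone; 7 methyl (1R,3S)-3-formyl-2,2-dimethylcyclopropane-1-carboxylate
Product: 8 methyl (1R,3S)-3-[(1E)-5-chloro-3,3-dimethylpent-1-en-1-yl]-2,2-dimethylcyclopropane-1-carboxylate
Conditions: 6, KHMDS, DME, −60 °C; then 7, −60 °C → rt; aq NH4Cl
Reagents that add atoms: none
Why: In the Julia–Kocienski olefination the pre-formed sulfonyl carbanion adds to the aldehyde faster than it removes the poorly acidic cyclopropyl C–H, and anti addition, Smiles rearrangement and elimination, reinforced by the tert-alkyl group, should give the E C10=C11 alkene with the cis cyclopropane intact.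

**Step 6**
Reactants: 8 the E-alkenyl cyclopropane ester
Product: 9 (1R,3S)-3-[(1E)-5-chloro-3,3-dimethylpent-1-en-1-yl]-2,2-dimethylcyclopropane-1-carboxylic acid
Conditions: LiOH·H2O, THF/MeOH/H2O, 45 °C; then 1 M HCl
Reagents that add atoms: lithium hydroxide, [Li+].[OH-]
Why: Saponification proceeds by acyl attack; hydroxide does not epimerise a cyclopropanecarboxylate α-carbon, and the chloride next to the quaternary centre is displaced only slowly.

**Step 7**
Reactants: 9 the cyclopropane acid; 10 2,2-dimethyl-1,3-dioxane-4,6-dione (Meldrum's acid)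
Product: 12 S-ethyl 3-{(1R,3S)-3-[(1E)-5-chloro-3,3-dimethylpent-1-en-1-yl]-2,2-dimethylcyclopropyl}-3-oxopropanethioate, via acyl Meldrum's acid 11 (not isolated)
Conditions: DCC, DMAP, CH2Cl2, 0 °C → rt; filter, acid wash; then EtSH, PhMe, 80 °C (sealed)
Reagents that add atoms: ethanethiol, CCS
Why: In the acyl Meldrum's acid homologation, C-acylation is followed by thermal loss of acetone and CO2 to an acylketene that the thiol traps, which adds C3 and C4 under near-neutral conditions without touching the cyclopropane centres.

**Step 8**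
Reactants: 12 the β-keto thioester
Product: 13 S-ethyl (2Z)-3-[(tert-butyldimethylsilyl)oxy]-3-{(1R,3S)-3-[(1E)-5-chloro-3,3-dimethylpent-1-en-1-yl]-2,2-dimethylcyclopropyl}prop-2-enethioate (cis-divinylcyclopropane)
Conditions: NaH, THF, 0 °C; TBSCl, 0 °C → rt
Reagents that add atoms: tert-butyldimethylsilyl chloride, CC(C)(C)[Si](C)(C)Cl
Why: In the O-silylation of the chelated sodium enolate, sodium bridges the two carbonyl oxygens and holds O2 cis to C4, and allylic strain against the cyclopropane disfavours the other isomer, so the Z C2=C3 enol ether should result.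

**Step 9**
Reactants: 13 the Z-silyl enol ether / E-alkene cis-divinylcyclopropane
Product: 14 S-ethyl (1S,7S)-2-[(tert-butyldimethylsilyl)oxy]-7-(4-chloro-2-methylbutan-2-yl)-4,4-dimethylcyclohepta-2,5-diene-1-carbothioate
Conditions: PhMe (0.02 M), BHT (5 mol %), base-washed sealed tube, 140 °C
Reagents that add atoms: none
Why: On heating, 13 reaches the boat conformer with both alkenyl arms over the three-membered ring, and a concerted suprafacial [3,3] shift makes C3–C11 while the strained C1–C7 bond breaks, which is the classical Cope rearrangement of a cis-divinylcyclopropane with a 2-siloxyvinyl arm. The ring C3–C2–C1–C8–C7–C10–C11 closes by ring expansion of the cyclopropane (bonding of the two alkene termini), and the new alkenes C1=C2 and C7=C10 are necessarily cis within it. C11 is fixed by chirality transfer from the (1R,3S)-cyclopropane, because the E geometry keeps the tert-alkyl group outside the boat and C3 can then reach only one face of C11. C3 is set cis to it by the Z enol ether (thioester outside the boat), but this centre is transient and is planarised in step 10. The selectivity needed is Cope shift over the homodienyl 1,5-hydrogen shift from the C8 methyl group syn to both arms; strain release, the donor siloxy group and the two outward substituents favour the Cope path, while BHT and base-washed glass hold back radical isomerisation and desilylation. That same syn methyl group raises the barrier, which is why 140 °C rather than ambient temperature is planned.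

**Step 10**
Reactants: 14 the cycloheptadiene enol silane
Product: 16 S-ethyl (3aR,8aR)-1,1,6,6-tetramethyl-4-oxo-1,2,3,4,5,6-hexahydroazulene-3a(8aH)-carbothioate (cis-fused; C4 and H11 on one face, C14 and C12 on the other), via tetrabutylammonium enolate 15 (not isolated)
Conditions: TBAF (1.1 equiv, dried), TBAI (10 mol %), THF, 0 → 50 °C
Reagents that add atoms: none
Why: Fluoride desilylation and proton shift to the more acidic C3 give the stabilised enolate, which closes by 5-exo-tet C-alkylation at C14; the tether on C11 can reach only the face of planar C3 on which C12 stands, so the cis ring fusion sets C3.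

**Step 11**
Reactants: 17 geranyl bromide; 18 triethyl phosphonoacetate
Product: 19 ethyl (4E)-2-(diethoxyphosphoryl)-5,9-dimethyldeca-4,8-dienoate
Conditions: NaH, THF, 0 °C; 17, 0 °C → rt
Reagents that add atoms: none
Why: SN2 alkylation of the stabilised phosphonate carbanion at the primary allylic bromide keeps the E alkene.

**Step 12**
Reactants: 19 the geranylated phosphonoacetate; 20 formaldehyde
Product: 21 ethyl (4E)-5,9-dimethyl-2-methylidenedeca-4,8-dienoate (ethyl 2-geranylacrylate)
Conditions: K2CO3, 37% aq 20, H2O, 80 °C
Reagents that add atoms: none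
Why: Horner–Wadsworth–Emmons methylenation with aqueous formaldehyde installs C6 as the terminal methylene group.

**Step 13**
Reactants: 21 ethyl 2-geranylacrylate
Product: 22 ethyl (4E)-5,9-dimethyl-2-[(phenylselanyl)methyl]deca-4,8-dienoate (racemic at C5)
Conditions: PhSeH, Et3N (10 mol %), CH2Cl2, 0 °C → rt
Reagents that add atoms: benzeneselenol, [SeH]c1ccccc1
Why: Base-catalysed conjugate (seleno-Michael) addition places the radical leaving group on C6 and ignores the unactivated trisubstituted alkenes.

**Step 14**
Reactants: 22 the β-seleno ester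
Product: 23 (4E)-5,9-dimethyl-2-[(phenylselanyl)methyl]deca-4,8-dienal
Conditions: DIBAL-H (1.05 equiv), PhMe, −78 °C; MeOH, Rochelle salt
Reagents that add atoms: none
Why: Partial ester reduction stops at the tetrahedral aluminate, which is stable at −78 °C, and the neutral work-up avoids β-elimination of selenolate.

**Step 15**
Reactants: 16 the hydroazulenone; 23 the β-seleno aldehyde
Product: 24 S-ethyl (3aR,5R,8aR)-5-{(4E)-1-hydroxy-5,9-dimethyl-2-[(phenylselanyl)methyl]deca-4,8-dien-1-yl}-1,1,6,6-tetramethyl-4-oxo-1,2,3,4,5,6-hexahydroazulene-3a(8aH)-carbothioate (C9 on the C4 face; C5/C9 epimers)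
Conditions: LDA (1.05 equiv), THF, −78 °C; 23, −78 °C, 20 min; AcOH/THF, −78 °C
Reagents that add atoms: none
Why: In this aldol addition C1 is the only enolisable carbon; lithium bridged between the enolate oxygen and the thioester carbonyl holds the closed Zimmerman–Traxler array on the convex face that bears C4, which sets C1, and short contact with a cold acidic quench limits selenolate elimination and lactonisation onto C4.

**Step 16**
Reactants: 24 the aldol
Product: 25 tricyclic alcohol with ring B (C1–C9–C5–C6–C7–C8) closed: the bridge C9H(OH)–C5H(geranyl)–C6H2 spans C1 and C7 on the C4 face, C10 is now CH2, and the thioester and cis-fused cyclopentane are unchanged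
Conditions: (TMS)3SiH (1.3 equiv) and AIBN (0.2 equiv) by syringe pump, PhMe (3 mM), 90 °C
Reagents that add atoms: none
Why: Silyl-radical abstraction of PhSe gives the primary C6 radical, which closes 6-exo-trig onto C7 (7-endo attack at C10 is slower); because C9 stands on the C4 face and the cyclopentane with the C12 methyl groups blocks the other face, C6 arrives on that same face and sets C7, and the slow hydrogen donor kept dilute limits premature reduction.

**Step 17**
Reactants: 25 the tricyclic alcohol
Product: 26 tricyclic C2,C9-diketone thioester (C1–H at the bridgehead, C5 epimers)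
Conditions: Dess–Martin periodinane, CH2Cl2, rt
Reagents that add atoms: none
Why: Dess–Martin oxidation of the hindered secondary alcohol is run after selenium has left the molecule, and C1 cannot epimerise because it is now a bridgehead.

**Step 18**
Reactants: 26 the diketone thioester
Product: 27 cage trione, the des-isobutyryl target (C2, C4 and C9 ketones, C5 quaternary with geranyl exo, C1–H)
Conditions: KHMDS (1.1 equiv), THF, −78 → 0 °C; aq NH4Cl
Reagents that add atoms: none
Why: In this transannular Claisen (Dieckmann-type) acylation, the enolate carbon C5 lies directly under the C4 thioester and attacks it axially on the only face it can reach, which fixes C5; loss of the weakly basic ethanethiolate makes formation of the non-enolisable C4/C9 diketone irreversible, whereas an enolate at bridgehead C1 cannot cyclise and is only a reversible resting state.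

**Step 19**
Reactants: 27 the cage trione; 28 isobutyryl chloride
Product: 29 CNP0313870.1 (1S,3S,5R,7R,11R in the numbering above)
Conditions: LiTMP (TMP, n-BuLi; 1.5 equiv), THF, −78 → −40 °C; 28, −78 °C → rt
Reagents that add atoms: none
Why: This is the bridgehead lithiation–acylation known for bicyclo[3.3.1]nonane-2,4,9-triones; C1–H is the only proton α to a carbonyl in 27, the hindered amide neither adds to nor reduces the ketones, and the geometrically fixed carbanion is acylated with retention on its open exo side.

**Compound list**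

| No. | Name | SMILES | Role |
|---|---|---|---|
| 1 | 3,3-dimethyloxolan-2-one | CC1(C)CCOC1=O | starting material |
| 2 | 4-chloro-2,2-dimethylbutanoyl chloride | ClCCC(C)(C)C(Cl)=O | intermediate |
| 3 | methyl 4-chloro-2,2-dimethylbutanoate | COC(=O)C(C)(C)CCCl | intermediate |
| 4 | 4-chloro-2,2-dimethylbutan-1-ol | OCC(C)(C)CCCl | intermediate |
| 5 | 5-[(4-chloro-2,2-dimethylbutyl)sulfanyl]-1-phenyl-1H-tetrazole | ClCCC(C)(C)CSc1nnnn1-c1ccccc1 | intermediate |
| 6 | 5-[(4-chloro-2,2-dimethylbutyl)sulfonyl]-1-phenyl-1H-tetrazole | ClCCC(C)(C)CS(=O)(=O)c1nnnn1-c1ccccc1 | intermediate |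
| 7 | methyl (1R,3S)-3-formyl-2,2-dimethylcyclopropane-1-carboxylate | COC(=O)[C@@H]1[C@H](C=O)C1(C)C | starting material |
| 8 | methyl (1R,3S)-3-[(1E)-5-chloro-3,3-dimethylpent-1-en-1-yl]-2,2-dimethylcyclopropane-1-carboxylate | COC(=O)[C@@H]1[C@H](/C=C/C(C)(C)CCCl)C1(C)C | intermediate |
| 9 | (1R,3S)-3-[(1E)-5-chloro-3,3-dimethylpent-1-en-1-yl]-2,2-dimethylcyclopropane-1-carboxylic acid | OC(=O)[C@@H]1[C@H](/C=C/C(C)(C)CCCl)C1(C)C | intermediate |
| 10 | 2,2-dimethyl-1,3-dioxane-4,6-dione | CC1(C)OC(=O)CC(=O)O1 | starting material |
| 11 | 5-acyl Meldrum's acid of 9 | CC1(C)OC(=O)C(C(=O)[C@@H]2[C@H](/C=C/C(C)(C)CCCl)C2(C)C)C(=O)O1 | intermediate |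
| 12 | S-ethyl 3-{(1R,3S)-3-[(1E)-5-chloro-3,3-dimethylpent-1-en-1-yl]-2,2-dimethylcyclopropyl}-3-oxopropanethioate | CCSC(=O)CC(=O)[C@@H]1[C@H](/C=C/C(C)(C)CCCl)C1(C)C | intermediate |
| 13 | (2Z)-TBS enol ether of 12 (cis-divinylcyclopropane) | CCSC(=O)/C=C(O[Si](C)(C)C(C)(C)C)/[C@@H]1[C@H](/C=C/C(C)(C)CCCl)C1(C)C | intermediate |
| 14 | S-ethyl (1S,7S)-2-[(tert-butyldimethylsilyl)oxy]-7-(4-chloro-2-methylbutan-2-yl)-4,4-dimethylcyclohepta-2,5-diene-1-carbothioate | CC1(C)C=C(O[Si](C)(C)C(C)(C)C)[C@@H](C(=O)SCC)[C@@H](C(C)(C)CCCl)C=C1 | intermediate |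
| 15 | tetrabutylammonium enolate of the desilylated β-keto thioester | CCSC(=O)C1=C([O-])CC(C)(C)C=C[C@@H]1C(C)(C)CCCl.CCCC[N+](CCCC)(CCCC)CCCC | intermediate |
| 16 | S-ethyl (3aR,8aR)-1,1,6,6-tetramethyl-4-oxo-1,2,3,4,5,6-hexahydroazulene-3a(8aH)-carbothioate | CC1(C)CC(=O)[C@@]2(C(=O)SCC)CCC(C)(C)[C@H]2C=C1 | intermediate |
| 17 | geranyl bromide | CC(C)=CCC/C(C)=C/CBr | starting material |
| 18 | triethyl phosphonoacetate | CCOC(=O)CP(=O)(OCC)OCC | starting material |
| 19 | ethyl (4E)-2-(diethoxyphosphoryl)-5,9-dimethyldeca-4,8-dienoate | CCOC(=O)C(C/C=C(\C)CCC=C(C)C)P(=O)(OCC)OCC | intermediate |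
| 20 | formaldehyde | C=O | starting material |
| 21 | ethyl (4E)-5,9-dimethyl-2-methylidenedeca-4,8-dienoate | CCOC(=O)C(=C)C/C=C(\C)CCC=C(C)C | intermediate |
| 22 | ethyl (4E)-5,9-dimethyl-2-[(phenylselanyl)methyl]deca-4,8-dienoate | CCOC(=O)C(C[Se]c1ccccc1)C/C=C(\C)CCC=C(C)C | intermediate |
| 23 | (4E)-5,9-dimethyl-2-[(phenylselanyl)methyl]deca-4,8-dienal | O=CC(C[Se]c1ccccc1)C/C=C(\C)CCC=C(C)C | intermediate |
| 24 | C1 aldol of 16 with 23 (C9 on the C4 face) | CC1(C)[C@H](C(O)C(C[Se]c3ccccc3)C/C=C(\C)CCC=C(C)C)C(=O)[C@@]2(C(=O)SCC)CCC(C)(C)[C@H]2C=C1 | intermediate |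
| 25 | tricyclic alcohol, ring B closed | CC1(C)[C@@H]2C(O)C(C/C=C(\C)CCC=C(C)C)C[C@H]1C[C@@H]3C(C)(C)CC[C@]3(C(=O)SCC)C2=O | intermediate |
| 26 | tricyclic C2,C9-diketone thioester | CC1(C)[C@@H]2C(=O)C(C/C=C(\C)CCC=C(C)C)C[C@H]1C[C@@H]3C(C)(C)CC[C@]3(C(=O)SCC)C2=O | intermediate |
| 27 | cage trione (des-isobutyryl target) | CC(C)=CCC/C(C)=C/C[C@@]12C[C@H]3C[C@@H]4C(C)(C)CC[C@]4(C1=O)C(=O)[C@@H](C2=O)C3(C)C | intermediate |
| 28 | isobutyryl chloride | CC(C)C(Cl)=O | starting material |
| 29 | CNP0313870.1 | CC(C)=CCC/C(C)=C/C[C@@]12C[C@H]3C[C@@H]4C(C)(C)CC[C@]4(C1=O)C(=O)[C@@](C(=O)C(C)C)(C2=O)C3(C)C | target |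

**Step count**

Total step count: 19. Longest linear sequence: 15 (steps 1–10 and 15–19).

**Steps most likely to fail**

**Step 9.**
- What may go wrong: the boat conformer is reached too slowly, because the C8 methyl group syn to both arms presses on the inward hydrogens at C3 and C11. The homodienyl hydrogen shift, loss of the silyl group or erosion of the enol ether geometry may then consume the precursor first.
- Fallback: the isolated silyl ether is abandoned.
  - The fallback sets out from 12, whose intramolecularly hydrogen-bonded Z-enol is itself a cis-divinylcyclopropane of locked geometry with a much smaller C2 substituent.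
  - Heating 12 in toluene should let this tautomer rearrange, and the enol formed tautomerises irreversibly to S-ethyl (7S)-7-(4-chloro-2-methylbutan-2-yl)-4,4-dimethyl-2-oxocyclohept-5-ene-1-carbothioate F1.
  - F1 is closed with Cs2CO3 and catalytic NaI in DMF, and the route is rejoined at 16.

**Step 18.**
- What may go wrong: enolisation may be slow or misdirected, with bridgehead C1–H removed instead of the shielded C5–H. Proton shuffling may then outrun attack on the hindered thioester.
- Fallback: the electrophile is changed.
  - The fallback sets out from 26. Fukuyama reduction (Et3SiH, Pd/C, acetone) converts the thioester into the C4 keto aldehyde F2.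
  - A reversible, amine- or alkoxide-catalysed transannular aldol addition of C5 to this far more electrophilic carbonyl gives the cage hydroxy diketone F3.
  - Dess–Martin oxidation of F3 rejoins the route at 27.

**Step 19.**
- What may go wrong: the bridgehead carbanion next to CMe2 may be captured poorly, through ketene formation from the acid chloride, O-acylation or attack on a second molecule of trione.
- Fallback: metalation and carbon–carbon bond formation are separated.
  - The fallback sets out from 27. The lithiated species is quenched with iodine to give the C1 bridgehead iodide F4.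
  - Iodine–magnesium exchange with i-PrMgCl gives a milder bridgehead nucleophile, which adds to isobutyraldehyde to give the C1 bridgehead carbinol F5.
  - Dess–Martin oxidation of F5 rejoins the route at 29.

**Further compounds**
F1 | step 9 | S-ethyl (7S)-7-(4-chloro-2-methylbutan-2-yl)-4,4-dimethyl-2-oxocyclohept-5-ene-1-carbothioate | CCSC(=O)C1C(=O)CC(C)(C)C=C[C@@H]1C(C)(C)CCCl
F2 | step 18 | C4 keto aldehyde (formyl analogue of 26) | CC1(C)[C@@H]2C(=O)C(C/C=C(\C)CCC=C(C)C)C[C@H]1C[C@@H]3C(C)(C)CC[C@]3(C=O)C2=O
F3 | step 18 | cage hydroxy diketone (C4 carbinol) | CC(C)=CCC/C(C)=C/C[C@@]12C[C@H]3C[C@@H]4C(C)(C)CC[C@]4(C1O)C(=O)[C@@H](C2=O)C3(C)C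
F4 | step 19 | C1 bridgehead iodide | CC(C)=CCC/C(C)=C/C[C@@]12C[C@H]3C[C@@H]4C(C)(C)CC[C@]4(C1=O)C(=O)[C@@](I)(C2=O)C3(C)C
F5 | step 19 | C1 bridgehead carbinol | CC(C)=CCC/C(C)=C/C[C@@]12C[C@H]3C[C@@H]4C(C)(C)CC[C@]4(C1=O)C(=O)[C@@](C(O)C(C)C)(C2=O)C3(C)C
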